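Ring A is built last, around the preformed stereocentre, by a Danheiser-type benzannulation. Ring A has oxygen at C1, C3 and C5, its only methyl ether at C1 lies para to the methine-bearing C4, and C2 and C6 can stay unsubstituted until the end; a 3-methoxyvinylketene and a siloxyalkyne give exactly this pattern. In one thermal operation the step closes ring A through the C3–C4, C5–C6 and C2–C3 bonds and delivers OMe, OH and OSi on the right carbons without touching the stereocentre. Its alkyne partner is an enantiopure triisopropylsilyl ynol ether whose propargylic carbon already bears H, isobutyl and a tribenzyl-protected phloroglucinol ring B, the centre being set by an oxazolidinone-directed alkylation.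

Key step: step 12

Remark: the stereocentre of the target is (R). In 28 the two open positions of each ring are interchanged by rotation about the aryl–methine bond, and in 29 each ring has one open position left, so late acetylation and prenylation raise no regiochemical question. 3-Methoxycyclobut-2-en-1-one is assumed not to be a stock item and is made from the ethoxy compound.

Step 1
Reactants: 1 2,4,6-trihydroxybenzaldehyde
Product: 2 2,4,6-tris(benzyloxy)benzaldehyde
Conditions: BnBr (3.6 equiv), K2CO3, DMF, rt → 60 °C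
Reagents that add atoms: benzyl bromide, BrCc1ccccc1
Why: Williamson etherification of all three phenols, in which the formyl group lowers the nucleophilicity of the ring carbons enough to suppress C-benzylation and mild heating brings the two hydrogen-bonded ortho hydroxyls to reaction.

Step 2
Reactants: 2 2,4,6-tris(benzyloxy)benzaldehyde
Product: 3 1,3,5-tris(benzyloxy)-2-(2-methoxyethenyl)benzene (E/Z mixture)
Conditions: MeOCH2PPh3Cl, KOtBu, THF, 0 °C; then 2, 0 °C → rt
Reagents that add atoms: (methoxymethyl)triphenylphosphonium chloride, COC[P+](c1ccccc1)(c1ccccc1)c1ccccc1.[Cl-]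
Why: Wittig methoxymethylenation with a non-stabilised ylide is reactive enough for this hindered, electron-rich aldehyde, and the alkene geometry is irrelevant because the enol ether is hydrolysed next.

Step 3
Reactants: 3 1,3,5-tris(benzyloxy)-2-(2-methoxyethenyl)benzene
Product: 5 [2,4,6-tris(benzyloxy)phenyl]acetic acid, via arylacetaldehyde 4 (not isolated)
Conditions: 2 M aq. HCl, THF, rt; then NaClO2, NaH2PO4, 2-methylbut-2-ene, t-BuOH/H2O, 0 °C → rt
Reagents that add atoms: water, O; sodium chlorite, [Na+].[O-]Cl=O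
Why: Acid hydrolysis of the enol ether releases the arylacetaldehyde, which is oxidised at once by Pinnick oxidation while 2-methylbut-2-ene traps hypochlorous acid before it can chlorinate the electron-rich ring.

Step 4
Reactants: 5 [2,4,6-tris(benzyloxy)phenyl]acetic acid; 6 (4R)-4-benzyl-1,3-oxazolidin-2-one
Product: 8 (4R)-4-benzyl-3-{[2,4,6-tris(benzyloxy)phenyl]acetyl}-1,3-oxazolidin-2-one, via mixed pivalic anhydride 7 (not isolated)
Conditions: t-BuCOCl, Et3N, THF, −20 °C; then LiCl, 6, −20 °C → rt
Reagents that add atoms: none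
Why: Mixed-anhydride N-acylation of the oxazolidinone, in which the LiCl/Et3N-activated auxiliary attacks the less hindered arylacetyl carbonyl of 7, so no alkyllithium is needed.

Step 5
Reactants: 8 (4R)-4-benzyl-3-{[2,4,6-tris(benzyloxy)phenyl]acetyl}-1,3-oxazolidin-2-one; 9 3-bromo-2-methylprop-1-ene
Product: 11 (4R)-4-benzyl-3-{(2R)-4-methyl-2-[2,4,6-tris(benzyloxy)phenyl]pent-4-enoyl}-1,3-oxazolidin-2-one, via sodium Z-enolate 10 (not isolated)
Conditions: NaN(SiMe3)2 (1.1 equiv), THF, −78 °C; then 9 (3 equiv), −78 → −40 °C; minor diastereomer removed by chromatography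
Reagents that add atoms: none
Why: Evans asymmetric alkylation, in which the chelated sodium (Z)-enolate is attacked by the reactive allylic bromide on the face opposite the C4 benzyl group of the (R)-auxiliary, which should set the (R) configuration at the new benzylic centre.

Step 6
Reactants: 11 (4R)-4-benzyl-3-{(2R)-4-methyl-2-[2,4,6-tris(benzyloxy)phenyl]pent-4-enoyl}-1,3-oxazolidin-2-one
Product: 12 (4R)-4-benzyl-3-{(2R)-4-methyl-2-[2,4,6-tris(benzyloxy)phenyl]pentanoyl}-1,3-oxazolidin-2-one
Conditions: H2 (3 atm), RhCl(PPh3)3 (5 mol %), PhMe/EtOH, rt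
Reagents that add atoms: none
Why: Homogeneous hydrogenation with RhCl(PPh3)3 saturates the 1,1-disubstituted alkene to the isobutyl group without hydrogenolysis of the benzyl ethers and without basic or acidic contact at the α-stereocentre.

Step 7
Reactants: 12 (4R)-4-benzyl-3-{(2R)-4-methyl-2-[2,4,6-tris(benzyloxy)phenyl]pentanoyl}-1,3-oxazolidin-2-one
Product: 13 (2R)-4-methyl-2-[2,4,6-tris(benzyloxy)phenyl]pentan-1-ol
Conditions: LiBH4, H2O (1 equiv), Et2O, 0 °C → rt
Reagents that add atoms: none
Why: Reductive cleavage of the N-acyl oxazolidinone by LiBH4 at the exocyclic carbonyl gives the primary alcohol under non-enolising conditions, so the stereocentre is kept and the auxiliary is recovered.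

Step 8
Reactants: 13 (2R)-4-methyl-2-[2,4,6-tris(benzyloxy)phenyl]pentan-1-ol
Product: 14 (2R)-4-methyl-2-[2,4,6-tris(benzyloxy)phenyl]pentanal
Conditions: Dess–Martin periodinane, CH2Cl2, 0 °C → rt; used crude at once
Reagents that add atoms: none
Why: Dess–Martin oxidation works near neutrality and at low temperature, which should deliver the configurationally labile α-aryl aldehyde without enolisation.

Step 9
Reactants: 14 (2R)-4-methyl-2-[2,4,6-tris(benzyloxy)phenyl]pentanal
Product: 15 1,3,5-tris(benzyloxy)-2-[(3S)-1,1-dibromo-5-methylhex-1-en-3-yl]benzene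
Conditions: CBr4 (2 equiv), PPh3 (4 equiv), CH2Cl2, 0 °C; then 14, −20 → 0 °C
Reagents that add atoms: carbon tetrabromide, BrC(Br)(Br)Br
Why: First stage of the Corey–Fuchs sequence, a Wittig-type dibromo-olefination with the preformed ylide that needs no base, after which the stereocentre is allylic and no longer enolisable.

Step 10
Reactants: 15 1,3,5-tris(benzyloxy)-2-[(3S)-1,1-dibromo-5-methylhex-1-en-3-yl]benzene
Product: 18 triisopropyl({(3S)-5-methyl-3-[2,4,6-tris(benzyloxy)phenyl]hex-1-yn-1-yl}oxy)silane, via lithium acetylide 16 (not isolated), via lithium ynolate 17 (not isolated)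
Conditions: n-BuLi (2.1 equiv), THF, −78 °C; cannulate into t-BuOOLi (from anhydrous t-BuOOH, LiN(SiMe3)2, THF, −78 °C), −78 → 0 °C; then i-Pr3SiOTf, −78 → 0 °C
Reagents that add atoms: tert-butyl hydroperoxide, CC(C)(C)OO; triisopropylsilyl trifluoromethanesulfonate, CC(C)[Si](C(C)C)(C(C)C)OS(=O)(=O)C(F)(F)F
Why: The second stage of the Corey–Fuchs reaction (bromine–lithium exchange, Fritsch–Buttenberg–Wiechell 1,2-hydride shift, deprotonation) leaves lithium acetylide 16, which is not quenched but oxidised by electrophilic oxygen transfer from lithium tert-butyl peroxide to ynolate 17 and then trapped on oxygen by the bulky silyl triflate, while the adjacent negative charge and the low temperature protect the benzylic–propargylic C–H.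

Step 11
Reactants: 19 3-ethoxycyclobut-2-en-1-one
Product: 21 3-methoxycyclobut-2-en-1-one, via cyclobutane-1,3-dione 20 (not isolated)
Conditions: 1 M aq. HCl, rt, concentrate; then Me3SiCHN2, MeOH/CH2Cl2, 0 °C; distil
Reagents that add atoms: water, O; (trimethylsilyl)diazomethane, C[Si](C)(C)C=[N+]=[N-]
Why: Acid hydrolysis of the vinylogous ester gives the strongly acidic, symmetrical dione, whose enol is O-methylated by the diazoalkane in methanol to a single enol ether, avoiding an alcohol exchange that could open the strained ring.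

Step 12
Reactants: 18 triisopropyl({(3S)-5-methyl-3-[2,4,6-tris(benzyloxy)phenyl]hex-1-yn-1-yl}oxy)silane; 21 3-methoxycyclobut-2-en-1-one
Product: 26 5-methoxy-2-{(1R)-3-methyl-1-[2,4,6-tris(benzyloxy)phenyl]butyl}-3-[(triisopropylsilyl)oxy]phenol, via 3-methoxyvinylketene 22 (not isolated), via vinylcyclobutenone 23 (not isolated), via dienylketene 24 (not isolated), via cyclohexadienone 25 (not isolated)
Conditions: 21 (2 equiv), PhMe, 80 °C, then 110 °C, sealed tube, argon
Reagents that add atoms: none
Why: Heat opens 21 by 4π electrocyclic cleavage to vinylketene 22, whose ketene unit undergoes a [2+2] cycloaddition with the ynol ether, the nucleophilic alkyne carbon that carries the stereocentre bonding to the ketene carbonyl carbon, and the resulting 2-vinylcyclobutenone 23 opens again to dienylketene 24. Ring A is then closed by a thermal disrotatory 6π electrocyclisation of 24 (ketene carbon to the CH2 terminus) to dienone 25, which tautomerises irreversibly to phenol 26; in net terms the alkyne is inserted between C1 and C2 of the cyclobutenone, so C3–C4 and C5–C6 of ring A are new bonds while C2–C3 is broken and made again. This is the Danheiser benzannulation of a cyclobutenone with a trialkylsiloxyalkyne, the established route to resorcinol monosilyl ethers, here run with a 3-alkoxy cyclobutenone. No stereocentre is formed (the sp3 carbon of 23 is lost on ring opening), and the existing benzylic–propargylic centre should be carried through because the cascade is neutral and free of acid, base and metal. The step needs regiocontrol in the [2+2], which the polarisation of the siloxyalkyne provides, and the position of OMe on 21, which places the methyl ether para to C4. Since the opening of 23 is reversible, only the dienylketene with the vinyl group cis to the ketene is drained by cyclisation, and the excess of 21 compensates for ketene dimerisation.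

Step 13
Reactants: 26 5-methoxy-2-{(1R)-3-methyl-1-[2,4,6-tris(benzyloxy)phenyl]butyl}-3-[(triisopropylsilyl)oxy]phenol
Product: 27 5-methoxy-2-{(1S)-3-methyl-1-[2,4,6-tris(benzyloxy)phenyl]butyl}benzene-1,3-diol
Conditions: Bu4NF, AcOH, THF, 0 °C
Reagents that add atoms: none
Why: Fluoride cleaves the aryl silyl ether selectively in the presence of benzyl ethers, and the acetic acid buffer keeps the liberated resorcinol from standing as a phenoxide (the descriptor changes by priority only, not in space).

Step 14
Reactants: 27 5-methoxy-2-{(1S)-3-methyl-1-[2,4,6-tris(benzyloxy)phenyl]butyl}benzene-1,3-diol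
Product: 28 2-[(1R)-1-(2,6-dihydroxy-4-methoxyphenyl)-3-methylbutyl]benzene-1,3,5-triol
Conditions: H2 (1 atm), 10% Pd/C, EtOAc/MeOH, rt
Reagents that add atoms: none
Why: Catalytic hydrogenolysis removes the three O-benzyl groups at a stage where no alkene or ketone is present, and the methyl ether and the diarylmethine C–C bonds are inert to it.

Step 15
Reactants: 28 2-[(1R)-1-(2,6-dihydroxy-4-methoxyphenyl)-3-methylbutyl]benzene-1,3,5-triol
Product: 29 1-{3-[(1R)-1-(3-acetyl-2,6-dihydroxy-4-methoxyphenyl)-3-methylbutyl]-2,4,6-trihydroxyphenyl}ethan-1-one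
Conditions: Ac2O (2.2 equiv), BF3·OEt2, 1,4-dioxane, 0 °C → rt; then aq. NaOAc
Reagents that add atoms: acetic anhydride, CC(=O)OC(C)=O
Why: Friedel–Crafts C-acetylation of two phloroglucinol-type rings, in which the first acetyl group deactivates its own ring so that the second equivalent should go to the other ring, while low temperature limits acid-induced cleavage at the diarylmethine.

Step 16
Reactants: 29 1-{3-[(1R)-1-(3-acetyl-2,6-dihydroxy-4-methoxyphenyl)-3-methylbutyl]-2,4,6-trihydroxyphenyl}ethan-1-one; 30 1-bromo-3-methylbut-2-ene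
Product: 31 1-{3-[(1R)-1-(3-acetyl-2,6-dihydroxy-4-methoxy-5-(3-methylbut-2-en-1-yl)phenyl)-3-methylbutyl]-2,4,6-trihydroxy-5-(3-methylbut-2-en-1-yl)phenyl}ethan-1-one
Conditions: 30 (2.2 equiv), 10% aq. KOH, 0 °C, short reaction time
Reagents that add atoms: none
Why: C-alkylation of acylphloroglucinol phenoxides with prenyl bromide in water, where hydrogen bonding to the phenoxide oxygens favours attack through carbon, should place one prenyl group on the single unsubstituted carbon of each ring.

Compound list
1 | 2,4,6-trihydroxybenzaldehyde | O=Cc1c(O)cc(O)cc1O | starting material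
2 | 2,4,6-tris(benzyloxy)benzaldehyde | O=Cc1c(OCc2ccccc2)cc(OCc2ccccc2)cc1OCc1ccccc1 | intermediate
3 | 1,3,5-tris(benzyloxy)-2-(2-methoxyethenyl)benzene, E/Z mixture | COC=Cc1c(OCc2ccccc2)cc(OCc2ccccc2)cc1OCc1ccccc1 | intermediate
4 | [2,4,6-tris(benzyloxy)phenyl]acetaldehyde | O=CCc1c(OCc2ccccc2)cc(OCc2ccccc2)cc1OCc1ccccc1 | intermediate
5 | [2,4,6-tris(benzyloxy)phenyl]acetic acid | OC(=O)Cc1c(OCc2ccccc2)cc(OCc2ccccc2)cc1OCc1ccccc1 | intermediate
6 | (4R)-4-benzyl-1,3-oxazolidin-2-one | O=C1N[C@H](Cc2ccccc2)CO1 | starting material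
7 | 2,2-dimethylpropanoic [2,4,6-tris(benzyloxy)phenyl]acetic anhydride | CC(C)(C)C(=O)OC(=O)Cc1c(OCc2ccccc2)cc(OCc2ccccc2)cc1OCc1ccccc1 | intermediate
8 | (4R)-4-benzyl-3-{[2,4,6-tris(benzyloxy)phenyl]acetyl}-1,3-oxazolidin-2-one | O=C(Cc1c(OCc2ccccc2)cc(OCc2ccccc2)cc1OCc1ccccc1)N1[C@H](Cc2ccccc2)COC1=O | intermediate
9 | 3-bromo-2-methylprop-1-ene | CC(=C)CBr | starting material
10 | sodium (1Z)-1-[(4R)-4-benzyl-2-oxo-1,3-oxazolidin-3-yl]-2-[2,4,6-tris(benzyloxy)phenyl]ethen-1-olate | [Na+].[O-]/C(=C\c1c(OCc2ccccc2)cc(OCc2ccccc2)cc1OCc1ccccc1)N1[C@H](Cc2ccccc2)COC1=O | intermediate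
11 | (4R)-4-benzyl-3-{(2R)-4-methyl-2-[2,4,6-tris(benzyloxy)phenyl]pent-4-enoyl}-1,3-oxazolidin-2-one | O=C([C@H](CC(C)=C)c1c(OCc2ccccc2)cc(OCc2ccccc2)cc1OCc1ccccc1)N1[C@H](Cc2ccccc2)COC1=O | intermediate
12 | (4R)-4-benzyl-3-{(2R)-4-methyl-2-[2,4,6-tris(benzyloxy)phenyl]pentanoyl}-1,3-oxazolidin-2-one | O=C([C@H](CC(C)C)c1c(OCc2ccccc2)cc(OCc2ccccc2)cc1OCc1ccccc1)N1[C@H](Cc2ccccc2)COC1=O | intermediate
13 | (2R)-4-methyl-2-[2,4,6-tris(benzyloxy)phenyl]pentan-1-ol | OC[C@H](CC(C)C)c1c(OCc2ccccc2)cc(OCc2ccccc2)cc1OCc1ccccc1 | intermediate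
14 | (2R)-4-methyl-2-[2,4,6-tris(benzyloxy)phenyl]pentanal | O=C[C@H](CC(C)C)c1c(OCc2ccccc2)cc(OCc2ccccc2)cc1OCc1ccccc1 | intermediate
15 | 1,3,5-tris(benzyloxy)-2-[(3S)-1,1-dibromo-5-methylhex-1-en-3-yl]benzene | BrC(Br)=C[C@H](CC(C)C)c1c(OCc2ccccc2)cc(OCc2ccccc2)cc1OCc1ccccc1 | intermediate
16 | lithium (3S)-5-methyl-3-[2,4,6-tris(benzyloxy)phenyl]hex-1-yn-1-ide | [Li+].[C-]#C[C@H](CC(C)C)c1c(OCc2ccccc2)cc(OCc2ccccc2)cc1OCc1ccccc1 | intermediate
17 | lithium (3S)-5-methyl-3-[2,4,6-tris(benzyloxy)phenyl]hex-1-yn-1-olate | [Li+].[O-]C#C[C@H](CC(C)C)c1c(OCc2ccccc2)cc(OCc2ccccc2)cc1OCc1ccccc1 | intermediate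
18 | triisopropyl({(3S)-5-methyl-3-[2,4,6-tris(benzyloxy)phenyl]hex-1-yn-1-yl}oxy)silane | CC(C)[Si](C(C)C)(C(C)C)OC#C[C@H](CC(C)C)c1c(OCc2ccccc2)cc(OCc2ccccc2)cc1OCc1ccccc1 | intermediate
19 | 3-ethoxycyclobut-2-en-1-one | CCOC1=CC(=O)C1 | starting material
20 | cyclobutane-1,3-dione | O=C1CC(=O)C1 | intermediate
21 | 3-methoxycyclobut-2-en-1-one | COC1=CC(=O)C1 | intermediate
22 | 3-methoxybuta-1,3-dien-1-one (3-methoxyvinylketene) | COC(=C)C=C=O | intermediate
23 | 4-(1-methoxyethenyl)-2-{(1R)-3-methyl-1-[2,4,6-tris(benzyloxy)phenyl]butyl}-3-[(triisopropylsilyl)oxy]cyclobut-2-en-1-one, both epimers at ring C4 | COC(=C)C1C(=O)C([C@H](CC(C)C)c2c(OCc3ccccc3)cc(OCc3ccccc3)cc2OCc2ccccc2)=C1O[Si](C(C)C)(C(C)C)C(C)C | intermediate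
24 | (3E)-5-methoxy-2-{(1R)-3-methyl-1-[2,4,6-tris(benzyloxy)phenyl]butyl}-3-[(triisopropylsilyl)oxy]hexa-1,3,5-trien-1-one | COC(=C)/C=C(O[Si](C(C)C)(C(C)C)C(C)C)\C(=C=O)[C@H](CC(C)C)c1c(OCc2ccccc2)cc(OCc2ccccc2)cc1OCc1ccccc1 | intermediate
25 | 5-methoxy-2-{(1R)-3-methyl-1-[2,4,6-tris(benzyloxy)phenyl]butyl}-3-[(triisopropylsilyl)oxy]cyclohexa-2,4-dien-1-one | COC1=CC(O[Si](C(C)C)(C(C)C)C(C)C)=C([C@H](CC(C)C)c2c(OCc3ccccc3)cc(OCc3ccccc3)cc2OCc2ccccc2)C(=O)C1 | intermediate
26 | 5-methoxy-2-{(1R)-3-methyl-1-[2,4,6-tris(benzyloxy)phenyl]butyl}-3-[(triisopropylsilyl)oxy]phenol | COc1cc(O)c([C@H](CC(C)C)c2c(OCc3ccccc3)cc(OCc3ccccc3)cc2OCc2ccccc2)c(O[Si](C(C)C)(C(C)C)C(C)C)c1 | intermediate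
27 | 5-methoxy-2-{(1S)-3-methyl-1-[2,4,6-tris(benzyloxy)phenyl]butyl}benzene-1,3-diol | COc1cc(O)c([C@H](CC(C)C)c2c(OCc3ccccc3)cc(OCc3ccccc3)cc2OCc2ccccc2)c(O)c1 | intermediate
28 | 2-[(1R)-1-(2,6-dihydroxy-4-methoxyphenyl)-3-methylbutyl]benzene-1,3,5-triol | COc1cc(O)c([C@H](CC(C)C)c2c(O)cc(O)cc2O)c(O)c1 | intermediate
29 | 1-{3-[(1R)-1-(3-acetyl-2,6-dihydroxy-4-methoxyphenyl)-3-methylbutyl]-2,4,6-trihydroxyphenyl}ethan-1-one | COc1cc(O)c([C@H](CC(C)C)c2c(O)cc(O)c(C(C)=O)c2O)c(O)c1C(C)=O | intermediate
30 | 1-bromo-3-methylbut-2-ene | CC(C)=CCBr | starting material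
31 | 1-{3-[(1R)-1-(3-acetyl-2,6-dihydroxy-4-methoxy-5-(3-methylbut-2-en-1-yl)phenyl)-3-methylbutyl]-2,4,6-trihydroxy-5-(3-methylbut-2-en-1-yl)phenyl}ethan-1-one | COc1c(CC=C(C)C)c(O)c([C@H](CC(C)C)c2c(O)c(CC=C(C)C)c(O)c(C(C)=O)c2O)c(O)c1C(C)=O | target

Total step count: 16. Longest linear sequence: 15 steps (steps 1–10, then 12–16); step 11 is the one-step side branch.

Steps most likely to fail

Step 12. The donor-substituted cyclobutenone 21 may open to the vinylketene too slowly at temperatures that siloxyalkyne 18 tolerates, so that 18 is lost by silyl migration or the ketene by dimerisation before the hindered [2+2] takes place. The fallback makes the same ketene 22 cold and by another route, the amine-induced 1,4-dehydrochlorination of an unsaturated acid chloride. It sets out from 18: (2E)-3-methoxybut-2-enoyl chloride F1, made from the commercial acid and oxalyl chloride, would be added slowly to 18 and Et3N in toluene at 0 °C → rt so that 22 is trapped as it forms. Brief warming to 80 °C should then carry 23 through 24 and 25, and the route is rejoined at 26.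

Step 16. The ambident phenoxides may alkylate on oxygen, take two prenyl groups on one ring or dearomatise by attack at an already substituted carbon, and base may start retro-Friedel–Crafts scrambling at the diarylmethine. The fallback changes from phenoxide alkylation to electrophilic aromatic substitution. It sets out from 29: 2-methylbut-3-en-2-ol and BF3·OEt2 in dioxane at rt generate the prenyl cation, which should attack the one free carbon of each ring, while O-alkylation is reversible under acid. The reaction is stopped early to limit chroman formation, and the route is rejoined at 31; no new compound is made on the way.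

Step 15. A second acetyl group may enter one ring, O-acetates may persist, or ipso-protonation may cleave the aryl–methine bond, with loss of optical purity. The fallback is a Houben–Hoesch acylation, which uses a nitrilium electrophile and stops itself. It sets out from 28: MeCN, ZnCl2 and dry HCl in Et2O at 0 °C should precipitate, after one acylation per ring, the bis(ketiminium) dichloride F2. Hydrolysis of F2 in warm water returns the route to 29.

Further compounds
F1 | step 12 | (2E)-3-methoxybut-2-enoyl chloride | CO/C(C)=C/C(Cl)=O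
F0 | step 16 | none | none
F2 | step 15 | 1-{3-[(1R)-1-(3-ethanimidoyl-2,6-dihydroxy-4-methoxyphenyl)-3-methylbutyl]-2,4,6-trihydroxyphenyl}ethan-1-imine dihydrochloride | COc1cc(O)c([C@H](CC(C)C)c2c(O)cc(O)c(C(C)=[NH2+])c2O)c(O)c1C(C)=[NH2+].[Cl-].[Cl-]
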